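**Retrosynthetic overview**
- The (Z)-4-oxodec-2-enoyl side chain is installed last, by Z-selective Still–Gennari olefination of a C7 phosphonoacetate with 2-oxooctanal.
- Ring B (δ-lactone, formed second) comes from oxidative lactonisation of a C1/C5 diol; the C3 acetate is added after that.
- The quaternary C4 centre and the C5 oxygen come from epoxidation of a 2-substituted dihydropyran followed by syn C-methylation with AlMe3.
- Key C3–C4 bond: the anomeric carbon of the dihydropyran is metalated (a masked acyl anion) and added to (S)-3-(benzyloxy)-2-methylpropanal under 1,3-chelation control.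
- Ring A (dihydropyran, formed first) comes from W(CO)6-catalysed cycloisomerisation of an alkynol built from a Sharpless-resolved epoxy alcohol by acetylide opening.

Assumption: core atoms are labelled C1–C9 along the chain (C1 lactone carbonyl, C2 CH(CH3), C3 CH–OAc, C4 quaternary C(CH3)–O, C5 CH–O of the lactone, C6 CH(CH3), C7 CH–O-acyl, C8 O–CH(CH3), C9 its methyl); ring A is the tetrahydropyran, ring B the δ-lactone; commercial 3-penten-2-ol (mainly E) is taken as racemic 1; the acid 22 is taken as commercially available.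

**Route**

Step 1
Reactants: 1 (E)-pent-3-en-2-ol (racemic)
Product: 2 (1S)-1-[(2S,3S)-3-methyloxiran-2-yl]ethan-1-ol
Conditions: Ti(OiPr)4 (10 mol %), L-(+)-DIPT (15 mol %), t-BuOOH (0.45 equiv), 4 Å MS, CH2Cl2, −20 °C
Reagents that add atoms: tert-butyl hydroperoxide, CC(C)(C)OO
Why: Sharpless kinetic resolution (asymmetric epoxidation): with L-(+)-DIPT the (S)-alcohol is epoxidised much faster than the (R)-alcohol and gives the erythro epoxy alcohol, so C8 is selected and C7 and C6 are set by the reagent; stopping below 50 % conversion keeps the ee high.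

Step 2
Reactants: 2 (1S)-1-[(2S,3S)-3-methyloxiran-2-yl]ethan-1-ol
Product: 3 triethyl{(1S)-1-[(2R,3S)-3-methyloxiran-2-yl]ethoxy}silane
Conditions: Et3SiCl, imidazole, CH2Cl2, 0 °C
Reagents that add atoms: chlorotriethylsilane, CC[Si](Cl)(CC)CC
Why: Standard silyl ether formation; the labile TES group blocks the C8 hydroxyl only until the C7 hydroxyl has been protected, and no stereocentre is touched.

Step 3
Reactants: 3 triethyl{(1S)-1-[(2R,3S)-3-methyloxiran-2-yl]ethoxy}silane
Product: 4 (2S,3R,4S)-4-methyl-2-(triethylsilyloxy)hex-5-yn-3-ol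
Conditions: acetylene, n-BuLi, THF, −78 °C; BF3·OEt2; then 3, −78 °C
Reagents that add atoms: lithium acetylide (made in the flask from acetylene, C#C, with n-BuLi), [Li+].[C-]#C
Why: Yamaguchi alkynylation, an SN2 epoxide opening with inversion at C6, the carbon remote from the inductively deactivating and shielding silyloxy-bearing carbon; this turns the trans-epoxide into the C6-methyl/C7-hydroxyl syn pair and leaves the C7/C8 anti diol pattern intact.

Step 4
Reactants: 4 (2S,3R,4S)-4-methyl-2-(triethylsilyloxy)hex-5-yn-3-ol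
Product: 6 (2S,3R,4S)-4-methyl-3-(triisopropylsilyloxy)hex-5-yn-2-ol, via bis-silyl ether 5 (not isolated)
Conditions: TIPSOTf, 2,6-lutidine, CH2Cl2, 0 °C → rt; then MeOH, PPTS, rt
Reagents that add atoms: triisopropylsilyl triflate, CC(C)[Si](C(C)C)(C(C)C)OS(=O)(=O)C(F)(F)F
Why: Silylation followed by selective acid methanolysis (a secondary TES ether is cleaved orders of magnitude faster than a TIPS ether), which leaves C7–O robustly protected and C8–OH free; no stereocentre is touched.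

Step 5
Reactants: 6 (2S,3R,4S)-4-methyl-3-(triisopropylsilyloxy)hex-5-yn-2-ol
Product: 7 (2S,3R,4S)-2,4-dimethyl-3-(triisopropylsilyloxy)-3,4-dihydro-2H-pyran
Conditions: W(CO)6 (25 mol %), DABCO, THF, hν (350 nm), 60 °C
Reagents that add atoms: none
Why: McDonald alkynol cycloisomerisation: the tungsten vinylidene formed from the terminal alkyne is attacked at its terminal carbon by the C8 hydroxyl (6-endo), closing ring A as a cyclic enol ether with C4–H free; the homopropargylic oxygen is blocked, so no dihydrofuran can form.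

Step 6
Reactants: 8 methyl (S)-3-hydroxy-2-methylpropanoate
Product: 9 methyl (S)-3-(benzyloxy)-2-methylpropanoate
Conditions: benzyl 2,2,2-trichloroacetimidate, TfOH (cat.), CH2Cl2/cyclohexane, rt
Reagents that add atoms: benzyl 2,2,2-trichloroacetimidate, ClC(Cl)(Cl)C(=N)OCc1ccccc1
Why: Acid-catalysed imidate benzylation, which avoids base and therefore epimerisation or β-elimination of the Roche ester; benzyl is chosen because it chelates in step 8.

Step 7
Reactants: 9 methyl (S)-3-(benzyloxy)-2-methylpropanoate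
Product: 10 (S)-3-(benzyloxy)-2-methylpropanal
Conditions: i-Bu2AlH, CH2Cl2, −78 °C; KNaC4H4O6 (aq) work-up
Reagents that add atoms: none
Why: Partial ester reduction through the stable tetrahedral aluminium hemiacetal at −78 °C; the aldehyde is used at once so the C2 centre does not epimerise.

Step 8
Reactants: 7 (2S,3R,4S)-2,4-dimethyl-3-(triisopropylsilyloxy)-3,4-dihydro-2H-pyran; 10 (S)-3-(benzyloxy)-2-methylpropanal
Product: 13 (1S,2S)-3-(benzyloxy)-1-[(4S,5R,6S)-4,6-dimethyl-5-(triisopropylsilyloxy)-5,6-dihydro-4H-pyran-2-yl]-2-methylpropan-1-ol, via lithiated glycal 11 (not isolated), via bromomagnesium glycal 12 (not isolated)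
Conditions: 7, t-BuLi, THF, −78 → 0 °C; MgBr2·OEt2, −78 °C; then 10, CH2Cl2, −78 °C; NH4Cl (aq)
Reagents that add atoms: none
Why: α-Metalation of the cyclic enol ether makes the anomeric carbon C4 (normally an oxocarbenium electrophile) a masked acyl anion, which adds to the aldehyde carbon C3 through the Cram–Reetz 1,3-chelate (Mg bridging C=O and the benzyloxy oxygen, attack anti to the C2 methyl) to give the 2,3-anti (3S) alcohol; adducts from the minor enantiomer of 7 are diastereomers and are removed here.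

Step 9
Reactants: 13 (1S,2S)-3-(benzyloxy)-1-[(4S,5R,6S)-4,6-dimethyl-5-(triisopropylsilyloxy)-5,6-dihydro-4H-pyran-2-yl]-2-methylpropan-1-ol
Product: 15 (2R,3S,4S,5R,6S)-2-[(1S,2S)-3-(benzyloxy)-1-hydroxy-2-methylpropyl]-2,4,6-trimethyl-5-(triisopropylsilyloxy)tetrahydro-2H-pyran-3-ol, via glycal epoxide 14 (not isolated)
Conditions: DMDO (acetone), CH2Cl2, −78 → 0 °C; concentrate cold; AlMe3 (4 equiv), CH2Cl2, −78 → 0 °C
Reagents that add atoms: dimethyldioxirane, CC1(C)OO1; trimethylaluminium, C[Al](C)C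
Why: Enol ether epoxidation followed by syn C-methylation, as used for angular methyl groups of ladder polyethers: DMDO attacks the face anti to the allylic C6 methyl, then AlMe3 ionises the anomeric C–O bond and delivers methyl to C4 from the aluminate on the face of the departing oxygen (axial attack), giving the axial C4 methyl cis to the equatorial C5 hydroxyl.

Step 10
Reactants: 15 (2R,3S,4S,5R,6S)-2-[(1S,2S)-3-(benzyloxy)-1-hydroxy-2-methylpropyl]-2,4,6-trimethyl-5-(triisopropylsilyloxy)tetrahydro-2H-pyran-3-ol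
Product: 16 (2S,3S)-3-[(2R,3S,4S,5R,6S)-3-hydroxy-2,4,6-trimethyl-5-(triisopropylsilyloxy)tetrahydro-2H-pyran-2-yl]-2-methylpropane-1,3-diol
Conditions: H2 (1 atm), Pd(OH)2/C, EtOAc, rt
Reagents that add atoms: none
Why: Hydrogenolysis of the benzyl ether; nothing else in 15 is reducible (no alkene, and the silyl ether and tertiary ether are inert).

Step 11
Reactants: 16 (2S,3S)-3-[(2R,3S,4S,5R,6S)-3-hydroxy-2,4,6-trimethyl-5-(triisopropylsilyloxy)tetrahydro-2H-pyran-2-yl]-2-methylpropane-1,3-diol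
Product: 19 (3R,4S,4aR,6S,7R,8S,8aS)-4-hydroxy-3,4a,6,8-tetramethyl-7-(triisopropylsilyloxy)hexahydropyrano[3,2-b]pyran-2(3H)-one, via hydroxy aldehyde 17 (not isolated), via lactol 18 (not isolated)
Conditions: TEMPO (20 mol %), PhI(OAc)2 (2.5 equiv), CH2Cl2, rt
Reagents that add atoms: none
Why: Oxidative lactonisation: the oxoammonium oxidises only the primary alcohol, the aldehyde is trapped by the equatorial C5 hydroxyl as the six-membered lactol and oxidised on to the trans-fused δ-lactone (ring B); the hindered secondary C3 hydroxyl is left alone and the neutral conditions do not epimerise C2.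

Step 12
Reactants: 19 (3R,4S,4aR,6S,7R,8S,8aS)-4-hydroxy-3,4a,6,8-tetramethyl-7-(triisopropylsilyloxy)hexahydropyrano[3,2-b]pyran-2(3H)-one
Product: 20 (3R,4S,4aS,6S,7R,8S,8aS)-3,4a,6,8-tetramethyl-2-oxo-7-(triisopropylsilyloxy)octahydropyrano[3,2-b]pyran-4-yl acetate
Conditions: Ac2O, DMAP (cat.), pyridine, rt
Reagents that add atoms: acetic anhydride, CC(=O)OC(C)=O
Why: DMAP-catalysed acylation of the only free hydroxyl (C3); the weak amine base avoids E1cB loss of the β-acyloxy group from the lactone.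

Step 13
Reactants: 20 (3R,4S,4aS,6S,7R,8S,8aS)-3,4a,6,8-tetramethyl-2-oxo-7-(triisopropylsilyloxy)octahydropyrano[3,2-b]pyran-4-yl acetate
Product: 21 (3R,4S,4aS,6S,7R,8R,8aS)-7-hydroxy-3,4a,6,8-tetramethyl-2-oxooctahydropyrano[3,2-b]pyran-4-yl acetate
Conditions: HF·pyridine, THF/pyridine, 0 °C → rt
Reagents that add atoms: none
Why: Fluoride-driven desilylation under buffered, non-basic conditions, so the acetate neither migrates nor eliminates and the lactone stays closed.

Step 14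
Reactants: 21 (3R,4S,4aS,6S,7R,8R,8aS)-7-hydroxy-3,4a,6,8-tetramethyl-2-oxooctahydropyrano[3,2-b]pyran-4-yl acetate; 22 2-[bis(2,2,2-trifluoroethoxy)phosphoryl]acetic acid
Product: 23 (3R,4S,4aS,6S,7R,8R,8aS)-4-acetoxy-3,4a,6,8-tetramethyl-2-oxooctahydropyrano[3,2-b]pyran-7-yl 2-[bis(2,2,2-trifluoroethoxy)phosphoryl]acetate
Conditions: DCC, DMAP (cat.), CH2Cl2, 0 °C → rt
Reagents that add atoms: none
Why: Steglich esterification; phosphonoacetic acids are activated readily and acylate even the flanked equatorial C7 hydroxyl with retention.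

Step 15
Reactants: 24 octane-1,2-diol (racemic)
Product: 25 2-oxooctanal
Conditions: (COCl)2, DMSO, CH2Cl2, −78 °C; Et3N, −78 → 0 °C
Reagents that add atoms: none
Why: Double Swern oxidation of a 1,2-diol gives the α-keto aldehyde without C–C cleavage; it is used crude and anhydrous.

Step 16
Reactants: 23 (3R,4S,4aS,6S,7R,8R,8aS)-4-acetoxy-3,4a,6,8-tetramethyl-2-oxooctahydropyrano[3,2-b]pyran-7-yl 2-[bis(2,2,2-trifluoroethoxy)phosphoryl]acetate; 25 2-oxooctanal
Product: 26 Botcinin J, (3R,4S,4aS,6S,7R,8R,8aS)-4-acetoxy-3,4a,6,8-tetramethyl-2-oxooctahydropyrano[3,2-b]pyran-7-yl (Z)-4-oxodec-2-enoate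
Conditions: 23, KN(SiMe3)2 (1.0 equiv), 18-crown-6, THF, −78 °C; then 25, −78 °C; NH4Cl (aq) at −78 °C
Reagents that add atoms: none
Why: Still–Gennari olefination: the electron-poor phosphonate anion adds to the aldehyde carbonyl (more electrophilic than the ketone) and the adduct collapses quickly under dissociating conditions to the kinetic Z-enoate; one equivalent of base at −78 °C deprotonates only the phosphonate and spares the β-acetoxy lactone.

**Compound list**
1 | (E)-pent-3-en-2-ol, racemic | C/C=C/C(C)O | starting material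
2 | (1S)-1-[(2S,3S)-3-methyloxiran-2-yl]ethan-1-ol | C[C@H](O)[C@@H]1O[C@H]1C | intermediate
3 | triethyl{(1S)-1-[(2R,3S)-3-methyloxiran-2-yl]ethoxy}silane | C[C@H](O[Si](CC)(CC)CC)[C@@H]1O[C@H]1C | intermediate
4 | (2S,3R,4S)-4-methyl-2-(triethylsilyloxy)hex-5-yn-3-ol | C#C[C@H](C)[C@@H](O)[C@H](C)O[Si](CC)(CC)CC | intermediate
5 | (2S,3R,4S)-4-methyl-2-(triethylsilyloxy)-3-(triisopropylsilyloxy)hex-5-yne | C#C[C@H](C)[C@@H](O[Si](C(C)C)(C(C)C)C(C)C)[C@H](C)O[Si](CC)(CC)CC | intermediate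
6 | (2S,3R,4S)-4-methyl-3-(triisopropylsilyloxy)hex-5-yn-2-ol | C#C[C@H](C)[C@@H](O[Si](C(C)C)(C(C)C)C(C)C)[C@H](C)O | intermediate
7 | (2S,3R,4S)-2,4-dimethyl-3-(triisopropylsilyloxy)-3,4-dihydro-2H-pyran | C[C@@H]1OC=C[C@H](C)[C@H]1O[Si](C(C)C)(C(C)C)C(C)C | intermediate
8 | methyl (S)-3-hydroxy-2-methylpropanoate | COC(=O)[C@@H](C)CO | starting material
9 | methyl (S)-3-(benzyloxy)-2-methylpropanoate | COC(=O)[C@@H](C)COCc1ccccc1 | intermediate
10 | (S)-3-(benzyloxy)-2-methylpropanal | O=C[C@@H](C)COCc1ccccc1 | intermediate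
11 | [(4S,5R,6S)-4,6-dimethyl-5-(triisopropylsilyloxy)-5,6-dihydro-4H-pyran-2-yl]lithium | C[C@@H]1OC([Li])=C[C@H](C)[C@H]1O[Si](C(C)C)(C(C)C)C(C)C | intermediate
12 | bromo[(4S,5R,6S)-4,6-dimethyl-5-(triisopropylsilyloxy)-5,6-dihydro-4H-pyran-2-yl]magnesium | C[C@@H]1OC([Mg]Br)=C[C@H](C)[C@H]1O[Si](C(C)C)(C(C)C)C(C)C | intermediate
13 | (1S,2S)-3-(benzyloxy)-1-[(4S,5R,6S)-4,6-dimethyl-5-(triisopropylsilyloxy)-5,6-dihydro-4H-pyran-2-yl]-2-methylpropan-1-ol | C[C@@H]1OC(=C[C@H](C)[C@H]1O[Si](C(C)C)(C(C)C)C(C)C)[C@@H](O)[C@@H](C)COCc2ccccc2 | intermediate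
14 | C4–C5 epoxide of 13 (2,7-dioxabicyclo[4.1.0]heptane), oxirane oxygen on the ring face opposite the C6 methyl | C[C@@H]1O[C@@]2([C@@H](O)[C@@H](C)COCc3ccccc3)O[C@H]2[C@H](C)[C@H]1O[Si](C(C)C)(C(C)C)C(C)C | intermediate
15 | (2R,3S,4S,5R,6S)-2-[(1S,2S)-3-(benzyloxy)-1-hydroxy-2-methylpropyl]-2,4,6-trimethyl-5-(triisopropylsilyloxy)tetrahydro-2H-pyran-3-ol | C[C@@H]1O[C@](C)([C@@H](O)[C@@H](C)COCc2ccccc2)[C@@H](O)[C@H](C)[C@H]1O[Si](C(C)C)(C(C)C)C(C)C | intermediate
16 | (2S,3S)-3-[(2R,3S,4S,5R,6S)-3-hydroxy-2,4,6-trimethyl-5-(triisopropylsilyloxy)tetrahydro-2H-pyran-2-yl]-2-methylpropane-1,3-diol | C[C@@H]1O[C@](C)([C@@H](O)[C@@H](C)CO)[C@@H](O)[C@H](C)[C@H]1O[Si](C(C)C)(C(C)C)C(C)C | intermediate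
17 | C1 aldehyde of 16 (3-hydroxy-2-methyl-3-pyranylpropanal, other centres as in 16) | C[C@@H]1O[C@](C)([C@@H](O)[C@@H](C)C=O)[C@@H](O)[C@H](C)[C@H]1O[Si](C(C)C)(C(C)C)C(C)C | intermediate
18 | δ-lactol of 17 closed onto the C5 hydroxyl (2-hydroxy analogue of 19, C1 anomers) | CC(C)[Si](C(C)C)(C(C)C)O[C@@H]1[C@@H](C)[C@@H]2OC(O)[C@H](C)[C@H](O)[C@@]2(C)O[C@H]1C | intermediate
19 | (3R,4S,4aR,6S,7R,8S,8aS)-4-hydroxy-3,4a,6,8-tetramethyl-7-(triisopropylsilyloxy)hexahydropyrano[3,2-b]pyran-2(3H)-one | CC(C)[Si](C(C)C)(C(C)C)O[C@@H]1[C@@H](C)[C@@H]2OC(=O)[C@H](C)[C@H](O)[C@@]2(C)O[C@H]1C | intermediate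
20 | (3R,4S,4aS,6S,7R,8S,8aS)-3,4a,6,8-tetramethyl-2-oxo-7-(triisopropylsilyloxy)octahydropyrano[3,2-b]pyran-4-yl acetate | CC(C)[Si](C(C)C)(C(C)C)O[C@@H]1[C@@H](C)[C@@H]2OC(=O)[C@H](C)[C@H](OC(C)=O)[C@@]2(C)O[C@H]1C | intermediate
21 | (3R,4S,4aS,6S,7R,8R,8aS)-7-hydroxy-3,4a,6,8-tetramethyl-2-oxooctahydropyrano[3,2-b]pyran-4-yl acetate | O[C@@H]1[C@@H](C)[C@@H]2OC(=O)[C@H](C)[C@H](OC(C)=O)[C@@]2(C)O[C@H]1C | intermediate
22 | 2-[bis(2,2,2-trifluoroethoxy)phosphoryl]acetic acid | OC(=O)CP(=O)(OCC(F)(F)F)OCC(F)(F)F | starting material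
23 | (3R,4S,4aS,6S,7R,8R,8aS)-4-acetoxy-3,4a,6,8-tetramethyl-2-oxooctahydropyrano[3,2-b]pyran-7-yl 2-[bis(2,2,2-trifluoroethoxy)phosphoryl]acetate | O=C(CP(=O)(OCC(F)(F)F)OCC(F)(F)F)O[C@@H]1[C@@H](C)[C@@H]2OC(=O)[C@H](C)[C@H](OC(C)=O)[C@@]2(C)O[C@H]1C | intermediate
24 | octane-1,2-diol, racemic | CCCCCCC(O)CO | starting material
25 | 2-oxooctanal | CCCCCCC(=O)C=O | intermediate
26 | Botcinin J | CCCCCCC(=O)/C=C\C(=O)O[C@@H]1[C@@H](C)[C@@H]2OC(=O)[C@H](C)[C@H](OC(C)=O)[C@@]2(C)O[C@H]1C | target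

**Totals and risk**

Total step count: 16. Longest linear sequence: 13 steps (steps 1–5, 8–14, 16).

The three steps most likely to fail:

Step 8 (diastereoselectivity at C3; the chelate may not outcompete Felkin addition). Fallback, setting out from 9 and 7 and coming back at 13: ester 9 is converted with MeNHOMe·HCl and i-PrMgCl into the Weinreb amide (S)-3-(benzyloxy)-N-methoxy-N,2-dimethylpropanamide F1. The lithiated glycal 11, made from 7 as in step 8 but without magnesium, acylates F1 at −78 °C to give the ketone (S)-3-(benzyloxy)-1-[(4S,5R,6S)-4,6-dimethyl-5-(triisopropylsilyloxy)-5,6-dihydro-4H-pyran-2-yl]-2-methylpropan-1-one F2. C3 is then set by reagent control instead of chelation: 2-methyl-CBS-oxazaborolidine of the required handedness with catecholborane at −78 °C, the alkenyl group acting as the large substituent, gives 13.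

Step 9 (facial selectivity of the epoxidation, lability of epoxide 14 next to a free hydroxyl, and dependence on syn delivery of methyl). Fallback, setting out from 13 and coming back at 15: 13 is epoxidised with DMDO as before, but 14 is quenched at −78 °C with methanol to give the stable methyl ketoside (3S,4S,5R,6S)-2-[(1S,2S)-3-(benzyloxy)-1-hydroxy-2-methylpropyl]-2-methoxy-4,6-dimethyl-5-(triisopropylsilyloxy)tetrahydro-2H-pyran-3-ol F3 (axial-methoxy anomer drawn; both anomers converge). F3 is purified, so facial isomers can be removed, and then ionised with TMSOTf in the presence of AlMe3 in CH2Cl2 at −78 °C. The free oxocarbenium ion takes up methyl along the axial trajectory, independent of syn delivery, to give 15.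

Step 16 (Z selectivity with a keto aldehyde and Z-to-E drift of the ene-dione). Fallback, setting out from 21 and coming back at 26: 21 is esterified with (diethoxyphosphoryl)acetic acid (DCC, DMAP) to give the phosphonoacetate (3R,4S,4aS,6S,7R,8R,8aS)-4-acetoxy-3,4a,6,8-tetramethyl-2-oxooctahydropyrano[3,2-b]pyran-7-yl 2-(diethoxyphosphoryl)acetate F4. Masamune–Roush olefination (LiCl, DBU, MeCN) with 25 gives the E isomer of the target, the (E)-4-oxodec-2-enoate F5. Irradiation at 350 nm in benzene then isomerises E to Z to a photostationary mixture, from which 26 is separated and the E isomer recycled.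

**Further compounds**
F1 | step 8 | (S)-3-(benzyloxy)-N-methoxy-N,2-dimethylpropanamide | CON(C)C(=O)[C@@H](C)COCc1ccccc1
F2 | step 8 | (S)-3-(benzyloxy)-1-[(4S,5R,6S)-4,6-dimethyl-5-(triisopropylsilyloxy)-5,6-dihydro-4H-pyran-2-yl]-2-methylpropan-1-one | C[C@@H]1OC(=C[C@H](C)[C@H]1O[Si](C(C)C)(C(C)C)C(C)C)C(=O)[C@@H](C)COCc2ccccc2
F3 | step 9 | (3S,4S,5R,6S)-2-[(1S,2S)-3-(benzyloxy)-1-hydroxy-2-methylpropyl]-2-methoxy-4,6-dimethyl-5-(triisopropylsilyloxy)tetrahydro-2H-pyran-3-ol, axial-methoxy anomer | C[C@@H]1O[C@](OC)([C@@H](O)[C@@H](C)COCc2ccccc2)[C@@H](O)[C@H](C)[C@H]1O[Si](C(C)C)(C(C)C)C(C)C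
F4 | step 16 | (3R,4S,4aS,6S,7R,8R,8aS)-4-acetoxy-3,4a,6,8-tetramethyl-2-oxooctahydropyrano[3,2-b]pyran-7-yl 2-(diethoxyphosphoryl)acetate | CCOP(=O)(CC(=O)O[C@@H]1[C@@H](C)[C@@H]2OC(=O)[C@H](C)[C@H](OC(C)=O)[C@@]2(C)O[C@H]1C)OCC
F5 | step 16 | (3R,4S,4aS,6S,7R,8R,8aS)-4-acetoxy-3,4a,6,8-tetramethyl-2-oxooctahydropyrano[3,2-b]pyran-7-yl (E)-4-oxodec-2-enoate | CCCCCCC(=O)/C=C/C(=O)O[C@@H]1[C@@H](C)[C@@H]2OC(=O)[C@H](C)[C@H](OC(C)=O)[C@@]2(C)O[C@H]1C
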